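I have decided to follow these flasks by the fraction of free monomer left, not by the fraction made, and to turn that fraction into a chain length at the very end.

| setting | violet | Sunday's | Saturday's |
|---|---|---|---|
| free monomer | 0.030 M | 0.020 M | 0.020 M |
| initiator | 1.7 mol% | 1.7 mol% | 1.7 mol% |
| remark | run made earlier |  |  |
| time |  | 15 h | 5.0 h |

- violet (time / min: monomer in chains / %): 8.00: 3.2; 12.0: 4.7; 20.0: 8.8; 30.0: 14.0; 50.0: 22.7; 90.0: 37.5

(each reading ± 0.3 percentage points)

- the average divides the monomer in chains by the number of chains begun, living and dead together
- the numbers in the tables scatter with a standard deviation of 0.3 percentage points
- the earlier runs do not show the number of chains; that part of a forecast is a guess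
- no earlier run changes the charge of initiator; that part of a forecast is a guess

- which of the two ends with the longer chains by the average number of monomer units in a chain (chains begun, living or dead) ("neither" if they lie within 10 %) (Sunday's / Saturday's / neither)
- average number of monomer units in a chain (chains begun, living or dead) at the end, Sunday's
- average number of monomer units in a chain (chains begun, living or dead) at the end, Saturday's

**What do the violet readings say?** Take the negative logarithm of the fraction left and divide it by the time. This gives 0.00503 /min at 30.0 min and 0.00522 /min at 90.0 min, so the violet run reads as a steady first-order loss.

**What do you take to the new charges?** I assume that this constant scales with the charge, since the loading is the same. That assumption is a guess. The factor is 0.667, which gives 0.00348 /min. The fraction left at the end is then 4.36 % for Sunday's and 35.2 % for Saturday's.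

**How does a fraction become a length?** The loading gives 58.8 as the charge ratio, the free monomer charged per initiator charged. The length is the fraction reacted times this ratio, divided by the start share, which is the number of chains begun per initiator charged.

**Where is that weakest?** The start share is the weak spot, since no earlier run shows the number of chains. With a share of one, I reckon 56.2 units for Sunday's and 38.1 for Saturday's. If the two shares are equal, Sunday's is longer, since it has less left.

The forecast names Sunday's, with 56 (range 47 to 68) for Sunday's and 38 (range 32 to 50) for Saturday's, on the ground “If every initiator starts one chain”.

The flask gives 93.0 units for Sunday's and 71.5 for Saturday's, so Sunday's ends longer.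

    free monomer + initiator → living end + monomer in chains (k = 200 /M/h)
    living end → dead end A (k = 0.183 /h)
    2 initiator → spent initiator B (k = 17600 /M/h)
    free monomer + living end → monomer in chains + living end, rate k4*[living end]*[free monomer] (k = 1620 /M/h)

Sunday's still holds 27 % of its free monomer at 15.0 h, more than my 4.36 %. With the charge ratio 58.8, the fraction reacted gives 42.9 units per initiator charged, so a length of 93.0 means a start share of 0.462. A neighbour flask with Sunday's recipe at 0.0050 M of free monomer leaves 72.0 % and reaches 35.8 units, a start share of 0.460.

The numbers in the tables stem from a simulated flask with constants of no real substance; scatter was added.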